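The electrophile is the yardstick here: amounts below are fractions of its charge.

the same everywhere: gas 0.33 mM (held)

|  | electrophile | nucleophile | remark | time |
|---|---|---|---|---|
| green | 10 mM | 0.53 equiv (fed, over 3.0 min) | run made earlier |  |
| amber | 10 mM | 0.79 equiv (fed, over 3.0 min) | run made earlier |  |
| red | 15 mM | 1.05 equiv (fed, over 3.0 min) | run made earlier |  |
| flask | 10 mM | 1.05 equiv (fed, over 3.0 min) |  | 4.0 min |

The flask takes 1.05 equiv of nucleophile over 3.0 min, like the red run, but holds 10 mM of electrophile against 15 mM, and the gas is held at 0.33 mM in both. So the red run serves as a guide, with its charge scaled.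

| run | time / min | target / % | electrophile / % |
|---|---|---|---|
| green | 0.667 | 6.0 | 93.8 |
| green | 1.33 | 10.6 | 86.7 |
| green | 2.00 | 14.7 | 78.9 |
| green | 3.00 | 20.5 | 67.1 |
| green | 4.00 | 20.6 | 61.2 |
| green | 5.00 | 22.1 | 56.7 |
| amber | 0.667 | 8.0 | 88.9 |
| amber | 1.33 | 15.6 | 79.8 |
| amber | 2.00 | 21.9 | 70.6 |
| amber | 3.00 | 32.2 | 53.4 |
| amber | 4.00 | 32.9 | 44.5 |
| amber | 5.00 | 28.5 | 42.0 |
| red | 1.00 | 14.2 | 80.1 |
| red | 2.00 | 25.6 | 58.8 |
| red | 3.00 | 38.8 | 34.8 |
| red | 4.00 | 37.5 | 29.1 |
| red | 5.00 | 35.8 | 23.4 |

(scatter of a reading: 1 percentage point)

- the analysis behind the earlier runs scatters by 1 percentage point, standard deviation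
- at the start none of the gas is in solution

But electrophile and target don't add up to the charge: at 5.00 min the red run lacks 40.8%. A zero for this gap is chance, with one electrophile meeting one target and two units of charge leaving per meeting. The gap would then grow as twice a constant times the charge times both fractions. From 3.00 min to 5.00 min, after the feed, the red readings give 22.1 /M/min: this is the loss constant, a second-order rate constant, gap per minute over twice the charge and both fractions.

If the fractions run alike at equal equivalents, the flask's gap is the red gap scaled by the charges, 22.3% at 4.0 min. Taking the red run's consumed 70.9% for the flask, this reckoning leaves 48.6% target.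

- amount of target in percent of the electrophile charged, at 50 s, 2.0 min and 4.0 min

The forecast gives 12.3%, 27.5% and 37%, on the ground that “formation roughly balances loss” after the feed. Its last figure differs from this reckoning, which stands higher.

The flask gives 13.0%, 29.4% and 43.3%.

    electrophile + nucleophile ⇌ acid set free + target (K = 24.0, k = 20.0 /M/s)
    nucleophile + acid set free ⇌ protonated nucleophile, settled at all times (K = 2.20 × 10⁵ /M)
    acid set free + free base ⇌ salt of the base, settled at all times (K = 3800 /M)
    gas ⇌ free base, rate k4*(csat - [free base]) (kL = 0.710 /s)
    electrophile + target → side product (k = 0.380 /M/s)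

At the end of the feed, 3.00 min, the flask holds 42.3% target and, counted in units of electrophile, 18.3% side product. At 4.0 min it holds 43.3% target and 25.2% side product. The loss constant, with the mean fractions of that minute, gives 6.71% of new gap. For the amber run from 3.00 min to 5.00 min it gives 12.8%, and the amber readings show 15.1%.

The data are simulated on assumed constants; scatter was added.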